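## Retrosynthetic overview

1. Both halves are the same C19 unit with the same spatial carbinol configuration, differing only in alkene geometry (E or Z) and hydration state (enol lactone or keto ester). Both are therefore drawn from one pair of chiral α-alkylidene-β-lactones, rather than esterifying a protected seco-acid with the finished butanolide.
2. The methyl ketone comes from a terminal alkyne by ester-assisted Au hydration (last step). The 5-methylene butanolide comes from a 4-pentynoic acid by Ag 5-exo-dig cyclisation.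
3. The inter-unit ester comes from strain-release acyl transfer: the alkoxide of the E hydroxy acid opens the Z alkylidene-β-lactone, which is both the activated acyl group and the protecting group of its own OH.
4. The E and Z alkylidene-β-lactones come from one selenoxide elimination on one cis-β-lactone. That lactone comes from a catalytic asymmetric ketene–ynal [2+2] (palmitoyl chloride + TMS-propynal), which sets both stereocentres of the target in one step.
5. Ring order: the oxetan-2-one is formed in step 1 and is sacrificial (opened in steps 4 and 5). The γ-methylene butanolide, the only ring of the target, is formed in step 6.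

**Assumptions**

- The SMILES is read as lactone half 3E,4S and acyl half 2Z,1'S. Both carbinol carbons have the same spatial arrangement.
- O-TMS-quinidine is taken to be the pseudo-enantiomer that gives the (3S,4S) lactone with this ynal. If it gives the antipode, O-TMS-quinine is used and nothing else changes.
- LDA and LiHMDS are used as purchased solutions.

## Route

**Step 1**
Reactants: 1 palmitoyl chloride; 2 3-(trimethylsilyl)prop-2-ynal
Product: 4 (3S,4S)-3-tetradecyl-4-[(trimethylsilyl)ethynyl]oxetan-2-one (cis), via tetradecylketene 3 (not isolated)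
Conditions: O-TMS-quinidine (10 mol %), LiClO4 (1 equiv), iPr2NEt, CH2Cl2/Et2O 2:1, −78 °C, slow addition of 1
Reagents that add atoms: none
Why: This is a cinchona-alkaloid/Lewis-acid catalysed acyl halide–aldehyde cyclocondensation (Wynberg-type ketene–aldehyde [2+2]), in which the chiral ammonium enolate of 3 adds to the Li+-activated, non-enolisable ynal through a closed transition state to give the cis-β-lactone; the C4 configuration set here becomes both carbinol centres of the target, and C3 is erased in step 3.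

**Step 2**
Reactants: 4 (3S,4S)-3-tetradecyl-4-[(trimethylsilyl)ethynyl]oxetan-2-one
Product: 6 (3R,4R)-3-(phenylselanyl)-3-tetradecyl-4-[(trimethylsilyl)ethynyl]oxetan-2-one (SePh trans to alkynyl; C4 spatially unchanged), via lithium enolate 5 (not isolated)
Conditions: LDA, THF, −78 °C; PhSeBr, −78 °C
Reagents that add atoms: phenylselenyl bromide, Br[Se]c1ccccc1; lithium diisopropylamide, [Li+].CC(C)[N-]C(C)C (only the Li+ of 5)
Why: This is α-selenenylation of an ester enolate; β-lactone enolates persist at −78 °C because β-elimination is stereoelectronically blocked in the planar four-membered ring, the electrophile enters anti to the C4 alkynyl group, and C4 is not touched.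

**Step 3**
Reactants: 6 (3R,4R)-3-(phenylselanyl)-3-tetradecyl-4-[(trimethylsilyl)ethynyl]oxetan-2-one
Product: 8 (3Z,4S)-3-tetradecylidene-4-[(trimethylsilyl)ethynyl]oxetan-2-one and 9 (3E,4S)-3-tetradecylidene-4-[(trimethylsilyl)ethynyl]oxetan-2-one (both kept; separated on silica gel), via selenoxide 7 (not isolated)
Conditions: mCPBA (1.05 equiv), CH2Cl2, −78 °C → rt
Reagents that add atoms: mCPBA, OOC(=O)c1cccc(Cl)c1 (supplies the O of 7, which leaves again in the elimination)
Why: This is a selenoxide syn-elimination (Ei) that can only run exocyclically, because the endocyclic path would give an oxetene; either diastereotopic chain CH2 hydrogen can reach Se–O, so both geometries form (expected Z:E about 1–3:1), which is what is wanted since Z is the acyl half and E the lactone half.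

**Step 4**
Reactants: 9 (3E,4S)-3-tetradecylidene-4-[(trimethylsilyl)ethynyl]oxetan-2-one
Product: 11 (2E)-2-[(1R)-1-hydroxyprop-2-yn-1-yl]hexadec-2-enoic acid (same spatial arrangement; the descriptor changes only because SiMe3 is lost), via lithium carboxylate 10 (not isolated)
Conditions: LiOH·H2O (4 equiv), THF/H2O 3:1, 0 °C → rt; 1 M HCl work-up
Reagents that add atoms: lithium hydroxide, [Li+].[OH-]
Why: This is BAc2 saponification of the strained lactone (acyl–O cleavage, so the carbinol C–O bond and its configuration are retained), followed in the same pot by hydroxide-induced protodesilylation of the alkynylsilane.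

**Step 5**
Reactants: 11 (2E)-2-[(1R)-1-hydroxyprop-2-yn-1-yl]hexadec-2-enoic acid; 8 (3Z,4S)-3-tetradecylidene-4-[(trimethylsilyl)ethynyl]oxetan-2-one
Product: 14 (2E)-2-[(1R)-1-({(2Z)-2-[(1S)-1-hydroxy-3-(trimethylsilyl)prop-2-yn-1-yl]hexadec-2-enoyl}oxy)prop-2-yn-1-yl]hexadec-2-enoic acid, via dilithium dianion 12 (not isolated), via dilithium salt of the coupled ester 13 (not isolated)
Conditions: 11 (1.5 equiv), LiHMDS (2.03 equiv per 11), THF, −78 °C; 8 (1.0 equiv) by syringe pump, −78 → −30 °C; 1 M HCl quench (excess 11 recovered)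
Reagents that add atoms: lithium hexamethyldisilazide, [Li+].C[Si](C)(C)[N-][Si](C)(C)C (only the Li+ of 12 and 13)
Why: Proposed new method: fragment coupling by strain-release acyl–oxygen opening of an α-alkylidene-β-lactone with the secondary lithium alkoxide of a hydroxy-acid dianion, the closest known reaction type being alcoholysis of β-lactones at the acyl carbon by hard alkoxides (LiOBn, NaOMe); 12 has no electrophilic site (its enol lactone is not yet built) and 8 has no free OH, so only the crossed E-alcohol/Z-acyl ester can form first, no carbinol C–O bond is broken so both centres and both alkene geometries are retained, ring strain prevents 13 from closing back to 8, and slow addition of 8 to excess 12 limits further acylation of 13.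

**Step 6**
Reactants: 14 (2E)-2-[(1R)-1-({(2Z)-2-[(1S)-1-hydroxy-3-(trimethylsilyl)prop-2-yn-1-yl]hexadec-2-enoyl}oxy)prop-2-yn-1-yl]hexadec-2-enoic acid
Product: 16 (3S,4E)-2-methylidene-5-oxo-4-tetradecylideneoxolan-3-yl (2Z)-2-[(1R)-1-hydroxyprop-2-yn-1-yl]hexadec-2-enoate, via desilylated diyne acid 15 (not isolated)
Conditions: AgNO3 (15 mol %), acetone/H2O 10:1, rt, dark
Reagents that add atoms: none
Why: Silver(I) π-acid catalysis performs two known reactions in one pot, protodesilylation of the alkynyl-SiMe3 via the silver acetylide and 5-exo-dig cycloisomerisation of the 4-pentynoic acid to the γ-methylene butanolide, and neither touches the esters, the alkenes or the stereocentres.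

**Step 7**
Reactants: 16 (3S,4E)-2-methylidene-5-oxo-4-tetradecylideneoxolan-3-yl (2Z)-2-[(1R)-1-hydroxyprop-2-yn-1-yl]hexadec-2-enoate
Product: 18 (3S,4E)-2-methylidene-5-oxo-4-tetradecylideneoxolan-3-yl (2Z)-2-[(1S)-1-hydroxy-2-oxopropyl]hexadec-2-enoate (target), via enol tautomer 17 (not isolated)
Conditions: Ph3PAuCl/AgSbF6 (2 mol % each), 1,4-dioxane, H2O (3 equiv), rt
Reagents that add atoms: water, O
Why: This is gold(I)-catalysed Markovnikov alkyne hydration with neighbouring-carbonyl assistance, in which the ester C=O attacks the Au-bound alkyne 5-exo-dig, water adds to the resulting cation, and the ortho-acid collapses by expelling the better leaving enol oxygen rather than the secondary alkoxide; the enol 17 then tautomerises to the methyl ketone at rt and near-neutral pH, where the enol lactone, the allylic ester and the epimerisable α-ketol centre survive.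

## Compound list

1 | palmitoyl chloride | CCCCCCCCCCCCCCCC(=O)Cl | starting material
2 | 3-(trimethylsilyl)prop-2-ynal | C[Si](C)(C)C#CC=O | starting material
3 | tetradecylketene | CCCCCCCCCCCCCCC=C=O | intermediate
4 | (3S,4S)-3-tetradecyl-4-[(trimethylsilyl)ethynyl]oxetan-2-one | O=C1O[C@H](C#C[Si](C)(C)C)[C@@H]1CCCCCCCCCCCCCC | intermediate
5 | lithium (4S)-3-tetradecyl-4-[(trimethylsilyl)ethynyl]-4H-oxet-2-olate | [Li+].[O-]C1=C(CCCCCCCCCCCCCC)[C@@H](C#C[Si](C)(C)C)O1 | intermediate
6 | (3R,4R)-3-(phenylselanyl)-3-tetradecyl-4-[(trimethylsilyl)ethynyl]oxetan-2-one | O=C1O[C@H](C#C[Si](C)(C)C)[C@@]1(CCCCCCCCCCCCCC)[Se]c1ccccc1 | intermediate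
7 | (3R,4R)-3-(benzeneseleninyl)-3-tetradecyl-4-[(trimethylsilyl)ethynyl]oxetan-2-one (mixture at Se) | O=C1O[C@H](C#C[Si](C)(C)C)[C@@]1(CCCCCCCCCCCCCC)[Se](=O)c1ccccc1 | intermediate
8 | (3Z,4S)-3-tetradecylidene-4-[(trimethylsilyl)ethynyl]oxetan-2-one | CCCCCCCCCCCCC/C=C1\C(=O)O[C@@H]1C#C[Si](C)(C)C | intermediate
9 | (3E,4S)-3-tetradecylidene-4-[(trimethylsilyl)ethynyl]oxetan-2-one | CCCCCCCCCCCCC/C=C1/C(=O)O[C@@H]1C#C[Si](C)(C)C | intermediate
10 | lithium (2E)-2-[(1S)-1-hydroxy-3-(trimethylsilyl)prop-2-yn-1-yl]hexadec-2-enoate | [Li+].[O-]C(=O)/C(=C/CCCCCCCCCCCCC)[C@H](O)C#C[Si](C)(C)C | intermediate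
11 | (2E)-2-[(1R)-1-hydroxyprop-2-yn-1-yl]hexadec-2-enoic acid | OC(=O)/C(=C/CCCCCCCCCCCCC)[C@H](O)C#C | intermediate
12 | dilithium (2E)-2-[(1R)-1-oxidoprop-2-yn-1-yl]hexadec-2-enoate | [Li+].[Li+].[O-]C(=O)/C(=C/CCCCCCCCCCCCC)[C@H]([O-])C#C | intermediate
13 | dilithium carboxylate/alkoxide salt of 14 | [Li+].[Li+].[O-]C(=O)/C(=C/CCCCCCCCCCCCC)[C@@H](C#C)OC(=O)/C(=C\CCCCCCCCCCCCC)[C@H]([O-])C#C[Si](C)(C)C | intermediate
14 | (2E)-2-[(1R)-1-({(2Z)-2-[(1S)-1-hydroxy-3-(trimethylsilyl)prop-2-yn-1-yl]hexadec-2-enoyl}oxy)prop-2-yn-1-yl]hexadec-2-enoic acid | OC(=O)/C(=C/CCCCCCCCCCCCC)[C@@H](C#C)OC(=O)/C(=C\CCCCCCCCCCCCC)[C@H](O)C#C[Si](C)(C)C | intermediate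
15 | (2E)-2-[(1R)-1-({(2Z)-2-[(1R)-1-hydroxyprop-2-yn-1-yl]hexadec-2-enoyl}oxy)prop-2-yn-1-yl]hexadec-2-enoic acid | OC(=O)/C(=C/CCCCCCCCCCCCC)[C@@H](C#C)OC(=O)/C(=C\CCCCCCCCCCCCC)[C@H](O)C#C | intermediate
16 | (3S,4E)-2-methylidene-5-oxo-4-tetradecylideneoxolan-3-yl (2Z)-2-[(1R)-1-hydroxyprop-2-yn-1-yl]hexadec-2-enoate | C=C1OC(=O)/C(=C/CCCCCCCCCCCCC)[C@@H]1OC(=O)/C(=C\CCCCCCCCCCCCC)[C@H](O)C#C | intermediate
17 | (3S,4E)-2-methylidene-5-oxo-4-tetradecylideneoxolan-3-yl (2Z)-2-[(1S)-1,2-dihydroxyprop-2-en-1-yl]hexadec-2-enoate (enol) | C=C1OC(=O)/C(=C/CCCCCCCCCCCCC)[C@@H]1OC(=O)/C(=C\CCCCCCCCCCCCC)[C@H](O)C(O)=C | intermediate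
18 | (3S,4E)-2-methylidene-5-oxo-4-tetradecylideneoxolan-3-yl (2Z)-2-[(1S)-1-hydroxy-2-oxopropyl]hexadec-2-enoate | C=C1OC(=O)/C(=C/CCCCCCCCCCCCC)[C@@H]1OC(=O)/C(=C\CCCCCCCCCCCCC)[C@H](O)C(C)=O | target

## Step count

- Total step count: 7.
- Longest linear sequence: 7 (1/2 → 4 → 6 → 9 → 11 → 14 → 16 → 18). Compound 8 branches off at step 3 and re-enters at step 5.

## Steps most likely to fail

**Step 5 (acyl transfer).**
Three things can go wrong:

- the alkoxide in 13 may compete with 12 for 8, giving oligo-esters;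
- the hindered lithium alkoxide may be too slow;
- the alkoxide may attack the alkynylsilane.

The fallback is conventional carboxyl activation with both functions masked. It sets out from 8 and 9 and comes back at 15. Brief saponification of 8 (LiOH 1.1 equiv, THF/H2O, 0 °C, 15 min, C–Si retained) gives (2Z)-2-[(1S)-1-hydroxy-3-(trimethylsilyl)prop-2-yn-1-yl]hexadec-2-enoic acid F1. TESCl/imidazole converts this into triethylsilyl (2Z)-2-[(1S)-1-(triethylsilyloxy)-3-(trimethylsilyl)prop-2-yn-1-yl]hexadec-2-enoate F2. Its silyl ester alone is hydrolysed (aq NaHCO3, THF) to (2Z)-2-[(1S)-1-(triethylsilyloxy)-3-(trimethylsilyl)prop-2-yn-1-yl]hexadec-2-enoic acid F3. Separately, 9 is opened with lithium 2-(trimethylsilyl)ethoxide (THF, −78 °C) to 2-(trimethylsilyl)ethyl (2E)-2-[(1S)-1-hydroxy-3-(trimethylsilyl)prop-2-yn-1-yl]hexadec-2-enoate F4. A Shiina esterification (2-methyl-6-nitrobenzoic anhydride, DMAP, Et3N) joins the two as 2-(trimethylsilyl)ethyl (2E)-2-[(1S)-1-({(2Z)-2-[(1S)-1-(triethylsilyloxy)-3-(trimethylsilyl)prop-2-yn-1-yl]hexadec-2-enoyl}oxy)-3-(trimethylsilyl)prop-2-yn-1-yl]hexadec-2-enoate F5. TBAF/AcOH (THF, 0 °C → rt) strips all silicon groups to give 15, which is isolated and cyclised under the step 6 conditions.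

**Step 7 (hydration next to an enol lactone).**
The risks are hydrolysis of the enol lactone, loss of the alcohol half from the ortho-acid intermediate, and Meyer–Schuster rearrangement.

The fallback is a biomimetic enol-ester acyl transfer, in which no alkyne is ever hydrated. It sets out from 8 and 12 and comes back at 18. LiOH (THF/H2O, rt) converts 8 into (2Z)-2-[(1R)-1-hydroxyprop-2-yn-1-yl]hexadec-2-enoic acid F6. AgNO3 (cat., acetone) cyclises it to (3Z,4S)-4-hydroxy-5-methylidene-3-tetradecylideneoxolan-2-one F7. TESCl/imidazole gives (3Z,4S)-5-methylidene-3-tetradecylidene-4-(triethylsilyloxy)oxolan-2-one F8. Adding F8 to 12 at −78 °C lets the alkoxide open the enol lactone. The expelled terminal enolate is protonated by an AcOH quench at −78 °C and becomes the methyl ketone directly, giving (2E)-2-[(1R)-1-({(2Z)-2-[(1S)-2-oxo-1-(triethylsilyloxy)propyl]hexadec-2-enoyl}oxy)prop-2-yn-1-yl]hexadec-2-enoic acid F9. AgNO3 (cat., acetone) closes the butanolide to (3S,4E)-2-methylidene-5-oxo-4-tetradecylideneoxolan-3-yl (2Z)-2-[(1S)-2-oxo-1-(triethylsilyloxy)propyl]hexadec-2-enoate F10. HF·pyridine (THF, 0 °C) then gives 18.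

**Step 3 (supply of both geometries).**
The elimination may give almost only one isomer, most likely Z. This fallback addresses only the isomer ratio, not a failure of the elimination itself.

The geometry is corrected after the elimination by energy-transfer isomerisation. The fallback sets out from 8, the isomer expected in surplus, and comes back at 9. Irradiation at 300 nm in degassed acetone (solvent and triplet sensitiser) at 0–10 °C drives the enoate to a photostationary mixture of about 1:1 of 8 and 9, which is re-chromatographed and recycled. The fallback makes no compound outside the list (F0).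

## Further compounds

F1 | step 5 | (2Z)-2-[(1S)-1-hydroxy-3-(trimethylsilyl)prop-2-yn-1-yl]hexadec-2-enoic acid | OC(=O)/C(=C\CCCCCCCCCCCCC)[C@H](O)C#C[Si](C)(C)C
F2 | step 5 | triethylsilyl (2Z)-2-[(1S)-1-(triethylsilyloxy)-3-(trimethylsilyl)prop-2-yn-1-yl]hexadec-2-enoate | CC[Si](CC)(CC)OC(=O)/C(=C\CCCCCCCCCCCCC)[C@H](O[Si](CC)(CC)CC)C#C[Si](C)(C)C
F3 | step 5 | (2Z)-2-[(1S)-1-(triethylsilyloxy)-3-(trimethylsilyl)prop-2-yn-1-yl]hexadec-2-enoic acid | OC(=O)/C(=C\CCCCCCCCCCCCC)[C@H](O[Si](CC)(CC)CC)C#C[Si](C)(C)C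
F4 | step 5 | 2-(trimethylsilyl)ethyl (2E)-2-[(1S)-1-hydroxy-3-(trimethylsilyl)prop-2-yn-1-yl]hexadec-2-enoate | C[Si](C)(C)CCOC(=O)/C(=C/CCCCCCCCCCCCC)[C@H](O)C#C[Si](C)(C)C
F5 | step 5 | 2-(trimethylsilyl)ethyl (2E)-2-[(1S)-1-({(2Z)-2-[(1S)-1-(triethylsilyloxy)-3-(trimethylsilyl)prop-2-yn-1-yl]hexadec-2-enoyl}oxy)-3-(trimethylsilyl)prop-2-yn-1-yl]hexadec-2-enoate | C[Si](C)(C)CCOC(=O)/C(=C/CCCCCCCCCCCCC)[C@@H](C#C[Si](C)(C)C)OC(=O)/C(=C\CCCCCCCCCCCCC)[C@H](O[Si](CC)(CC)CC)C#C[Si](C)(C)C
F6 | step 7 | (2Z)-2-[(1R)-1-hydroxyprop-2-yn-1-yl]hexadec-2-enoic acid | OC(=O)/C(=C\CCCCCCCCCCCCC)[C@H](O)C#C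
F7 | step 7 | (3Z,4S)-4-hydroxy-5-methylidene-3-tetradecylideneoxolan-2-one | C=C1OC(=O)/C(=C\CCCCCCCCCCCCC)[C@@H]1O
F8 | step 7 | (3Z,4S)-5-methylidene-3-tetradecylidene-4-(triethylsilyloxy)oxolan-2-one | C=C1OC(=O)/C(=C\CCCCCCCCCCCCC)[C@@H]1O[Si](CC)(CC)CC
F9 | step 7 | (2E)-2-[(1R)-1-({(2Z)-2-[(1S)-2-oxo-1-(triethylsilyloxy)propyl]hexadec-2-enoyl}oxy)prop-2-yn-1-yl]hexadec-2-enoic acid | OC(=O)/C(=C/CCCCCCCCCCCCC)[C@@H](C#C)OC(=O)/C(=C\CCCCCCCCCCCCC)[C@H](O[Si](CC)(CC)CC)C(C)=O
F10 | step 7 | (3S,4E)-2-methylidene-5-oxo-4-tetradecylideneoxolan-3-yl (2Z)-2-[(1S)-2-oxo-1-(triethylsilyloxy)propyl]hexadec-2-enoate | C=C1OC(=O)/C(=C/CCCCCCCCCCCCC)[C@@H]1OC(=O)/C(=C\CCCCCCCCCCCCC)[C@H](O[Si](CC)(CC)CC)C(C)=O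
F0 | step 3 | none | none
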